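**Plan**

- Retrosynthesis: the six aryl methyl ethers are cut last. Ring B is then cut at C3–C4 and C5–C6, the two =CH2 groups of the resulting diene are taken back to an alkyne plus ethylene, and the alkyne is cut at ring A–C(sp). The remaining cuts are the aryl–C(=O) bonds of rings A and D and the ring C–chain bond.
- Enabling feature: in ring B the hydroxylated carbons C4 and C5 are adjacent and lie opposite C1 (nonyl chain) and C2 (bond to ring A). C6–C1–C2–C3 therefore maps onto a 2-aryl-3-alkylbuta-1,3-diene and C4–C5 onto vinylene carbonate.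
- Forward order: ring C plus chain is joined to an iodinated ring A aldehyde to give the ring A iodide, and ring D is acylated with the undecynoic chain. The two halves are joined by Sonogashira coupling, ethylene metathesis gives the diene, ring B closes by [4+2] cycloaddition, and aromatization and demethylation finish the route.
- Stereochemistry: the target has no stereocentre. The cis carbinol centres of the cycloadduct come from suprafacial addition of the cyclic Z-dienophile and are erased on aromatization; the carbinol of step 4 is racemic and is oxidized away.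

Key step: step 10

Assumption: ring A is the 2,4-dioxygenated 3-acylphenyl ring, ring B the biaryl catechol (C1 chain, C2 ring A, C4/C5 oxygenated), ring C the terminal catechol and ring D the 2,6-dioxygenated benzoyl ring; all chiral intermediates are racemic. Ring A is iodinated as the aldehyde before ring C is attached, because the two electron-rich rings could not be told apart by an iodinating agent later.

**Route**

Step 1
Reactants: 1 8-bromooctanoic acid; 2 1,2-dimethoxybenzene
Product: 4 8-bromo-1-(3,4-dimethoxyphenyl)octan-1-one, via 8-bromooctanoyl chloride 3 (not isolated)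
Conditions: (COCl)2, DMF (cat.), CH2Cl2, 0 °C to rt, evaporate; then 2, AlCl3 (1.1 equiv), CH2Cl2, 0 °C
Reagents that add atoms: none
Why: Friedel–Crafts acylation of 1,2-dimethoxybenzene occurs para to a methoxy group, and a primary alkyl bromide is not ionized by AlCl3 at 0 °C, so the bromoacyl chain should be installed at C4 only.

Step 2
Reactants: 4 8-bromo-1-(3,4-dimethoxyphenyl)octan-1-one
Product: 5 4-(8-bromooctyl)-1,2-dimethoxybenzene
Conditions: Et3SiH (3 equiv), CF3CO2H, rt
Reagents that add atoms: none
Why: Ionic hydrogenation reduces an electron-rich aryl ketone to the methylene through the stabilized benzylic cation and leaves the primary bromide and the methyl ethers untouched.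

Step 3
Reactants: 6 2,6-dimethoxybenzaldehyde
Product: 7 3-iodo-2,6-dimethoxybenzaldehyde
Conditions: N-iodosuccinimide (1.05 equiv), CF3CO2H (cat.), MeCN, rt
Reagents that add atoms: N-iodosuccinimide, O=C1CCC(=O)N1I
Why: Electrophilic aromatic iodination is directed to C3 by both methoxy groups (ortho to one, para to the other) and by the meta-directing formyl group, so the coupling handle of ring A is set before ring C is present.

Step 4
Reactants: 5 4-(8-bromooctyl)-1,2-dimethoxybenzene; 7 3-iodo-2,6-dimethoxybenzaldehyde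
Product: 9 rac-9-(3,4-dimethoxyphenyl)-1-(3-iodo-2,6-dimethoxyphenyl)nonan-1-ol, via [8-(3,4-dimethoxyphenyl)octyl]magnesium bromide 8 (not isolated)
Conditions: Mg, I2 (cat.), THF, 50 °C; then added to 7, THF, −78 to 0 °C; aq. NH4Cl
Reagents that add atoms: none
Why: Grignard addition to the aldehyde at −78 °C is far faster than iodine–magnesium exchange between a primary alkylmagnesium halide and an electron-rich aryl iodide, inverse addition keeps the organometallic from being in excess, and the new carbinol centre forms racemic and is removed in step 5.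

Step 5
Reactants: 9 rac-9-(3,4-dimethoxyphenyl)-1-(3-iodo-2,6-dimethoxyphenyl)nonan-1-ol
Product: 10 9-(3,4-dimethoxyphenyl)-1-(3-iodo-2,6-dimethoxyphenyl)nonan-1-one (ring A iodide)
Conditions: Dess–Martin periodinane (1.3 equiv), CH2Cl2, 0 °C to rt
Reagents that add atoms: none
Why: Dess–Martin oxidation converts the hindered benzylic carbinol into the ketone under near-neutral conditions that spare the aryl iodide and the electron-rich rings.

Step 6
Reactants: 11 undec-10-ynoic acid
Product: 12 N-methoxy-N-methylundec-10-ynamide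
Conditions: 1,1'-carbonyldiimidazole, CH2Cl2, rt; then MeNHOMe·HCl, rt
Reagents that add atoms: N,O-dimethylhydroxylamine hydrochloride, CNOC.Cl
Why: Acyl imidazolide formation followed by aminolysis (Weinreb amide synthesis) runs at room temperature without any base strong enough to touch the terminal alkyne.

Step 7
Reactants: 12 N-methoxy-N-methylundec-10-ynamide; 13 1,3-dimethoxybenzene
Product: 15 1-(2,6-dimethoxyphenyl)undec-10-yn-1-one, via (2,6-dimethoxyphenyl)lithium 14 (not isolated)
Conditions: 13 (2.5 equiv), n-BuLi (2.4 equiv), THF, 0 °C to rt; then 12, −78 to 0 °C; aq. NH4Cl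
Reagents that add atoms: none
Why: Directed ortho-lithiation of 1,3-dimethoxybenzene occurs at C2 between the two methoxy groups, one equivalent of the aryllithium is spent on the acetylenic C–H and the remainder adds once to the Weinreb amide, whose chelated tetrahedral adduct releases the ketone only on work-up (Weinreb ketone synthesis).

Step 8
Reactants: 10 9-(3,4-dimethoxyphenyl)-1-(3-iodo-2,6-dimethoxyphenyl)nonan-1-one; 15 1-(2,6-dimethoxyphenyl)undec-10-yn-1-one
Product: 16 1-(2,6-dimethoxyphenyl)-11-{3-[9-(3,4-dimethoxyphenyl)nonanoyl]-2,4-dimethoxyphenyl}undec-10-yn-1-one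
Conditions: PdCl2(PPh3)2 (5 mol%), CuI (10 mol%), Et3N/THF, 50 °C, degassed
Reagents that add atoms: none
Why: Sonogashira coupling of an aryl iodide with a terminal alkyne is reliable under these amine conditions, and both ketones are inert because no strong base is present.

Step 9
Reactants: 16 1-(2,6-dimethoxyphenyl)-11-{3-[9-(3,4-dimethoxyphenyl)nonanoyl]-2,4-dimethoxyphenyl}undec-10-yn-1-one; 17 ethylene
Product: 18 1-(2,6-dimethoxyphenyl)-11-{3-[9-(3,4-dimethoxyphenyl)nonanoyl]-2,4-dimethoxyphenyl}-10-methylidenedodec-11-en-1-one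
Conditions: RuCl2(H2IMes)(PCy3)(=CHPh) (second-generation Grubbs catalyst, 10 mol%), 17 (1 atm), toluene, 80 °C
Reagents that add atoms: none
Why: Cross enyne metathesis of an internal alkyne with ethylene, in which the ruthenium methylidene adds across the triple bond and the resulting vinylcarbene is released by ethylene, places one methylene on each former alkyne carbon and so gives the 2,3-disubstituted buta-1,3-diene directly.

Step 10
Reactants: 18 1-(2,6-dimethoxyphenyl)-11-{3-[9-(3,4-dimethoxyphenyl)nonanoyl]-2,4-dimethoxyphenyl}-10-methylidenedodec-11-en-1-one; 19 vinylene carbonate (1,3-dioxol-2-one)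
Product: 20 rac-(3aR,7aS)-5-{3-[9-(3,4-dimethoxyphenyl)nonanoyl]-2,4-dimethoxyphenyl}-6-[9-(2,6-dimethoxyphenyl)-9-oxononyl]-3a,4,7,7a-tetrahydro-1,3-benzodioxol-2-one (cis-fused cyclohexene carbonate)
Conditions: 19 (10 equiv), BHT (5 mol%), o-xylene, sealed tube, 170 °C
Reagents that add atoms: none
Why: The s-cis conformer of diene 18 (C6–C1–C2–C3 of the future ring B) and the C=C bond of vinylene carbonate 19 (C4–C5) combine in a concerted, thermally allowed suprafacial [4+2] cycloaddition that forms C3–C4 and C5–C6 together. The closest known reaction type is the Diels–Alder addition of vinylene carbonate to 2,3-disubstituted buta-1,3-dienes at 150–180 °C. Ring B closes as a cyclohexene by this intermolecular [4+2] annulation, both ring bonds arising in one pericyclic event, while the five-membered carbonate ring is carried in by the dienophile and ends cis-fused. The two new stereocentres C4 and C5 are set cis because the Z geometry locked in the cyclic dienophile is transferred suprafacially; the adduct is racemic, no endo/exo question arises since the diene termini are unsubstituted, and both centres disappear in step 12. Regiochemistry is not at stake because the dienophile is symmetric, so the only selectivity needed is cycloaddition over self-dimerization or radical polymerization of the diene; this is secured by the 1,1-disubstituted, unactivated character of each diene double bond (a poor 2π partner), the large excess of 19 and the radical inhibitor. The aryl ketones and methyl ethers are spectators at this temperature.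

Step 11
Reactants: 20 cis-fused cyclohexene carbonate
Product: 21 rac-1-(2,6-dimethoxyphenyl)-9-[(4R,5S)-2-{3-[9-(3,4-dimethoxyphenyl)nonanoyl]-2,4-dimethoxyphenyl}-4,5-dihydroxycyclohex-1-en-1-yl]nonan-1-one (cis-diol)
Conditions: K2CO3 (cat.), MeOH, rt
Reagents that add atoms: none
Why: Base-catalysed transesterification with methanol opens the five-membered cyclic carbonate to dimethyl carbonate and the cis-diol without touching the aryl ketones or methyl ethers, and neither carbinol centre can epimerize.

Step 12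
Reactants: 21 cis-diol
Product: 23 1-(2,6-dimethoxyphenyl)-9-(2-{3-[9-(3,4-dimethoxyphenyl)nonanoyl]-2,4-dimethoxyphenyl}-4,5-dihydroxyphenyl)nonan-1-one (ring B catechol), via ring B cyclohex-4-ene-1,2-dione 22 (not isolated)
Conditions: DMSO (6 equiv), (CF3CO)2O (4 equiv), CH2Cl2, −78 °C; then Et3N, −78 °C to rt; 1 M HCl work-up under argon
Reagents that add atoms: none
Why: Activated-dimethyl-sulfoxide (Swern-type) oxidation of both carbinols gives the cyclohex-4-ene-1,2-dione, whose enolization toward C3 and C6 under the amine base is driven by aromatization, so the two cis stereocentres are erased and ring B emerges as the free catechol.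

Step 13
Reactants: 23 ring B catechol
Product: 24 giganteone A, 9-(3,4-dihydroxyphenyl)-1-(3-{2-[9-(2,6-dihydroxyphenyl)-9-oxononyl]-4,5-dihydroxyphenyl}-2,6-dihydroxyphenyl)nonan-1-one
Conditions: BBr3 (15 equiv), CH2Cl2, −78 °C to rt; then H2O/MeOH, 0 °C
Reagents that add atoms: none
Why: BBr3 cleaves aryl methyl ethers by boron coordination and bromide attack at methyl, helped at rings A and D by chelation to the ortho carbonyl, and the acylphenol and catechol products are stable to the reagent and to the aqueous quench.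

**Compound list**

1 | 8-bromooctanoic acid | OC(=O)CCCCCCCBr | starting material
2 | 1,2-dimethoxybenzene | COc1ccccc1OC | starting material
3 | 8-bromooctanoyl chloride (not isolated) | ClC(=O)CCCCCCCBr | intermediate
4 | 8-bromo-1-(3,4-dimethoxyphenyl)octan-1-one | BrCCCCCCCC(=O)c1ccc(OC)c(OC)c1 | intermediate
5 | 4-(8-bromooctyl)-1,2-dimethoxybenzene | BrCCCCCCCCc1ccc(OC)c(OC)c1 | intermediate
6 | 2,6-dimethoxybenzaldehyde | COc1cccc(OC)c1C=O | starting material
7 | 3-iodo-2,6-dimethoxybenzaldehyde | COc1ccc(I)c(OC)c1C=O | intermediate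
8 | [8-(3,4-dimethoxyphenyl)octyl]magnesium bromide (not isolated) | Br[Mg]CCCCCCCCc1ccc(OC)c(OC)c1 | intermediate
9 | rac-9-(3,4-dimethoxyphenyl)-1-(3-iodo-2,6-dimethoxyphenyl)nonan-1-ol (racemic carbinol) | OC(CCCCCCCCc1ccc(OC)c(OC)c1)c1c(OC)ccc(I)c1OC | intermediate
10 | 9-(3,4-dimethoxyphenyl)-1-(3-iodo-2,6-dimethoxyphenyl)nonan-1-one (ring A iodide) | O=C(CCCCCCCCc1ccc(OC)c(OC)c1)c1c(OC)ccc(I)c1OC | intermediate
11 | undec-10-ynoic acid | C#CCCCCCCCCC(=O)O | starting material
12 | N-methoxy-N-methylundec-10-ynamide | C#CCCCCCCCCC(=O)N(C)OC | intermediate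
13 | 1,3-dimethoxybenzene | COc1cccc(OC)c1 | starting material
14 | (2,6-dimethoxyphenyl)lithium (not isolated) | [Li]c1c(OC)cccc1OC | intermediate
15 | 1-(2,6-dimethoxyphenyl)undec-10-yn-1-one | C#CCCCCCCCCC(=O)c1c(OC)cccc1OC | intermediate
16 | 1-(2,6-dimethoxyphenyl)-11-{3-[9-(3,4-dimethoxyphenyl)nonanoyl]-2,4-dimethoxyphenyl}undec-10-yn-1-one | O=C(CCCCCCCCC#Cc1ccc(OC)c(C(=O)CCCCCCCCc2ccc(OC)c(OC)c2)c1OC)c1c(OC)cccc1OC | intermediate
17 | ethylene | C=C | starting material
18 | 1-(2,6-dimethoxyphenyl)-11-{3-[9-(3,4-dimethoxyphenyl)nonanoyl]-2,4-dimethoxyphenyl}-10-methylidenedodec-11-en-1-one (diene) | C=C(c1ccc(OC)c(C(=O)CCCCCCCCc2ccc(OC)c(OC)c2)c1OC)C(=C)CCCCCCCCC(=O)c1c(OC)cccc1OC | intermediate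
19 | vinylene carbonate (1,3-dioxol-2-one) | O=C1OC=CO1 | starting material
20 | rac-(3aR,7aS)-5-{3-[9-(3,4-dimethoxyphenyl)nonanoyl]-2,4-dimethoxyphenyl}-6-[9-(2,6-dimethoxyphenyl)-9-oxononyl]-3a,4,7,7a-tetrahydro-1,3-benzodioxol-2-one (cis-fused, racemic, one enantiomer drawn) | O=C1O[C@@H]2CC(c3ccc(OC)c(C(=O)CCCCCCCCc4ccc(OC)c(OC)c4)c3OC)=C(CCCCCCCCC(=O)c3c(OC)cccc3OC)C[C@@H]2O1 | intermediate
21 | rac-1-(2,6-dimethoxyphenyl)-9-[(4R,5S)-2-{3-[9-(3,4-dimethoxyphenyl)nonanoyl]-2,4-dimethoxyphenyl}-4,5-dihydroxycyclohex-1-en-1-yl]nonan-1-one (cis-diol, racemic, one enantiomer drawn) | O[C@@H]1CC(c2ccc(OC)c(C(=O)CCCCCCCCc3ccc(OC)c(OC)c3)c2OC)=C(CCCCCCCCC(=O)c2c(OC)cccc2OC)C[C@@H]1O | intermediate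
22 | 1-(2,6-dimethoxyphenyl)-9-(2-{3-[9-(3,4-dimethoxyphenyl)nonanoyl]-2,4-dimethoxyphenyl}-4,5-dioxocyclohex-1-en-1-yl)nonan-1-one (ene-dione, not isolated) | O=C1CC(c2ccc(OC)c(C(=O)CCCCCCCCc3ccc(OC)c(OC)c3)c2OC)=C(CCCCCCCCC(=O)c2c(OC)cccc2OC)CC1=O | intermediate
23 | 1-(2,6-dimethoxyphenyl)-9-(2-{3-[9-(3,4-dimethoxyphenyl)nonanoyl]-2,4-dimethoxyphenyl}-4,5-dihydroxyphenyl)nonan-1-one (ring B catechol) | O=C(CCCCCCCCc1cc(O)c(O)cc1-c1ccc(OC)c(C(=O)CCCCCCCCc2ccc(OC)c(OC)c2)c1OC)c1c(OC)cccc1OC | intermediate
24 | giganteone A (achiral) | O=C(CCCCCCCCc1cc(O)c(O)cc1-c1ccc(O)c(C(=O)CCCCCCCCc2ccc(O)c(O)c2)c1O)c1c(O)cccc1O | target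

**Step count**

Total: 13 steps. Longest linear sequence: 10 steps (1, 2, 4, 5, 8, 9, 10, 11, 12, 13).

**Steps most likely to fail**

Step 9. After alkyne insertion the ruthenium vinylcarbene can be held as a chelate by the ortho-methoxy oxygen of ring A, and the internal aryl alkyne is hindered, so turnover may stall or alkyne oligomerization may take over. The fallback builds the diene by coupling two 1,1-disubstituted vinyl partners; it sets out from 10 and 15 and returns at 18. Iodide 10 would undergo Stille coupling with tributyl(ethynyl)stannane (Pd(PPh3)4, toluene, 90 °C) to give the terminal aryl alkyne 9-(3,4-dimethoxyphenyl)-1-(3-ethynyl-2,6-dimethoxyphenyl)nonan-1-one F1. Copper-catalysed Markovnikov protoboration ((SIMes)CuCl, NaOt-Bu, B2pin2, MeOH, THF, rt) should then give 9-(3,4-dimethoxyphenyl)-1-{2,6-dimethoxy-3-[1-(4,4,5,5-tetramethyl-1,3,2-dioxaborolan-2-yl)ethenyl]phenyl}nonan-1-one F2. Alkynone 15 would be converted by Markovnikov hydroiodination (NaI, Me3SiCl, H2O, MeCN, rt) into 1-(2,6-dimethoxyphenyl)-10-iodoundec-10-en-1-one F3. Suzuki–Miyaura coupling of F2 with F3 (PdCl2(dppf), K3PO4, THF/H2O, 50 °C) should deliver diene 18.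

Step 10. At the temperature vinylene carbonate needs, thermal polymerization or dimerization of the diene, or decomposition of the dienophile, may outrun the cycloaddition. The fallback forms the same two ring bonds with a much more reactive two-carbon partner and introduces the oxygens afterwards; it sets out from 18 and returns at 21. Diene 18 and (E)-1,2-bis(phenylsulfonyl)ethene (toluene, 110 °C) should give rac-1-(2,6-dimethoxyphenyl)-9-[(4R,5R)-2-{3-[9-(3,4-dimethoxyphenyl)nonanoyl]-2,4-dimethoxyphenyl}-4,5-bis(phenylsulfonyl)cyclohex-1-en-1-yl]nonan-1-one F4. Reductive elimination with buffered sodium amalgam (Na(Hg), NaH2PO4, MeOH/THF, −20 °C, kept cold to spare the twisted aryl ketones) would give 1-(2,6-dimethoxyphenyl)-9-(2-{3-[9-(3,4-dimethoxyphenyl)nonanoyl]-2,4-dimethoxyphenyl}cyclohexa-1,4-dien-1-yl)nonan-1-one F5. Dihydroxylation of its unhindered disubstituted C4=C5 bond (OsO4 cat., 4-methylmorpholine N-oxide, acetone/H2O) in preference to the tetrasubstituted C1=C2 bond should give cis-diol 21.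

Step 12. The second oxidation may stop at the hydroxy ketone, or the freshly formed catechol may be attacked by excess activated sulfoxide (methylthiomethylation) or air-oxidized during the basic phase. The fallback deliberately overshoots to the quinone level and comes back by reduction; it sets out from 21 and returns at 23. 2-Iodoxybenzoic acid (IBX, 3.5 equiv, DMSO, rt) oxidizes 1,2-diols to 1,2-diones without C–C cleavage and carries the resulting catechol on to 4-[9-(2,6-dimethoxyphenyl)-9-oxononyl]-5-{3-[9-(3,4-dimethoxyphenyl)nonanoyl]-2,4-dimethoxyphenyl}cyclohexa-3,5-diene-1,2-dione F6. This would be reduced without delay (Na2S2O4, EtOAc/H2O, rt) to catechol 23.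

**Further compounds**

F1 | step 9 | 9-(3,4-dimethoxyphenyl)-1-(3-ethynyl-2,6-dimethoxyphenyl)nonan-1-one | C#Cc1ccc(OC)c(C(=O)CCCCCCCCc2ccc(OC)c(OC)c2)c1OC
F2 | step 9 | 9-(3,4-dimethoxyphenyl)-1-{2,6-dimethoxy-3-[1-(4,4,5,5-tetramethyl-1,3,2-dioxaborolan-2-yl)ethenyl]phenyl}nonan-1-one | C=C(B1OC(C)(C)C(C)(C)O1)c1ccc(OC)c(C(=O)CCCCCCCCc2ccc(OC)c(OC)c2)c1OC
F3 | step 9 | 1-(2,6-dimethoxyphenyl)-10-iodoundec-10-en-1-one | C=C(I)CCCCCCCCC(=O)c1c(OC)cccc1OC
F4 | step 10 | rac-1-(2,6-dimethoxyphenyl)-9-[(4R,5R)-2-{3-[9-(3,4-dimethoxyphenyl)nonanoyl]-2,4-dimethoxyphenyl}-4,5-bis(phenylsulfonyl)cyclohex-1-en-1-yl]nonan-1-one (trans, racemic, one enantiomer drawn) | O=S(=O)(c1ccccc1)[C@@H]2CC(c3ccc(OC)c(C(=O)CCCCCCCCc4ccc(OC)c(OC)c4)c3OC)=C(CCCCCCCCC(=O)c3c(OC)cccc3OC)C[C@H]2S(=O)(=O)c1ccccc1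
F5 | step 10 | 1-(2,6-dimethoxyphenyl)-9-(2-{3-[9-(3,4-dimethoxyphenyl)nonanoyl]-2,4-dimethoxyphenyl}cyclohexa-1,4-dien-1-yl)nonan-1-one | O=C(CCCCCCCCC1=C(c2ccc(OC)c(C(=O)CCCCCCCCc3ccc(OC)c(OC)c3)c2OC)CC=CC1)c1c(OC)cccc1OC
F6 | step 12 | 4-[9-(2,6-dimethoxyphenyl)-9-oxononyl]-5-{3-[9-(3,4-dimethoxyphenyl)nonanoyl]-2,4-dimethoxyphenyl}cyclohexa-3,5-diene-1,2-dione | O=C1C=C(CCCCCCCCC(=O)c2c(OC)cccc2OC)C(c2ccc(OC)c(C(=O)CCCCCCCCc3ccc(OC)c(OC)c3)c2OC)=CC1=O
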